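C8 is bought. Everything else is relayed from it or set by reagent control, and the γ-lactone is closed last by inserting CO2 between C11 and C6.

1. Retrosynthesis, in order: O9–Si; then O–C6 and C11–C12 together, so the lactone gives back CO2 and a ten-membered γ-mesyloxy alkenylboronate; C2=C3 (back to the alkyne); C9–C10 (Nozaki–Hiyama–Kishi); C6–C7 (allylboration); O8–acyl.
2. Enabling feature: in the ring O/C12/C11/C7/C6, the sp2 carbon C11 and the carbinol carbon C6 stand 1,3 across C7, so O=C=O is exactly the missing O–C12 edge. C6 is flanked by the C4–C5 oxirane, which blocks ionisation and favours SN2, and C11 can carry boron.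
3. Forward: both oxiranes come first (two Sharpless epoxidations). Allene diboration gives twin borons: the allylic one joins C6–C7 and the vinylic one waits on C11. The ten-membered ring closes at C9–C10, the alkyne becomes the Z-alkene, and the γ-lactone is made last from CO2.
4. Stereochemistry: C8 is bought (D-glyceraldehyde). C4/C5 and C2'/C3' come from D-(−)-tartrate reagent control. C6/C7 are set together in one matched Z-allylboration relayed from C5 and C8. C9 comes from the macrocyclic transition state. C6 is built as 6R and inverted to 6S by the key step, which fixes the trans ring fusion.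

Key step: step 20

Remark: germacrane numbering of the target is used throughout (ring C1–C10, lactone C11–C13, ester carbon C14, methyl C15, acyl C1'–C5'). Compounds 1, 5 and 10 are assumed to be purchasable.

Step 1
Reactants: 1 methyl angelate (methyl (Z)-2-methylbut-2-enoate)
Product: 2 (Z)-2-methylbut-2-en-1-ol
Conditions: DIBAL-H (2.2 equiv), CH2Cl2, −78 to 0 °C; Rochelle salt
Reagents that add atoms: none
Why: 1,2-reduction of an enoate with DIBAL-H should stop at the allylic alcohol and, with no acid or radical source present, should keep the labile Z geometry.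

Step 2
Reactants: 2 (Z)-2-methylbut-2-en-1-ol
Product: 3 [(2R,3S)-2,3-dimethyloxiran-2-yl]methanol
Conditions: Ti(OiPr)4 (10 mol %), D-(−)-diethyl tartrate (12 mol %), t-BuOOH, 4 Å MS, CH2Cl2, −20 °C
Reagents that add atoms: tert-butyl hydroperoxide CC(C)(C)OO
Why: Sharpless asymmetric epoxidation, in which D-(−)-tartrate directs oxygen to the face that gives 2R and syn addition to the Z-alkene fixes 3S (CH2OH and the C3 methyl cis).

Step 3
Reactants: 3 [(2R,3S)-2,3-dimethyloxiran-2-yl]methanol
Product: 4 (2S,3S)-2,3-dimethyloxirane-2-carboxylic acid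
Conditions: TEMPO (cat.), PhI(OAc)2 (2.2 equiv), MeCN–H2O 1:1, rt
Reagents that add atoms: water O
Why: TEMPO/PhI(OAc)2 oxidation takes the primary alcohol through the aldehyde hydrate to the acid under near-neutral conditions that spare the oxirane; no centre is touched (the C2 descriptor changes only by priority).

Step 4
Reactants: 5 (E)-3-methylpent-2-en-4-yn-1-ol
Product: 6 [(2R,3R)-3-ethynyl-3-methyloxiran-2-yl]methanol
Conditions: Ti(OiPr)4 (10 mol %), D-(−)-diethyl tartrate (12 mol %), t-BuOOH, 4 Å MS, CH2Cl2, −20 °C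
Reagents that add atoms: tert-butyl hydroperoxide CC(C)(C)OO
Why: Sharpless asymmetric epoxidation of an E-3,3-disubstituted allylic alcohol, in which D-(−)-tartrate sets C5 as R and syn addition to the E-alkene sets C4 as R (alkynyl trans to CH2OH).

Step 5
Reactants: 6 [(2R,3R)-3-ethynyl-3-methyloxiran-2-yl]methanol
Product: 7 3-[(2R,3R)-3-(hydroxymethyl)-2-methyloxiran-2-yl]prop-2-ynal
Conditions: n-BuLi (2.1 equiv), THF, −78 °C; DMF, −78 to 0 °C; inverse quench into aq NH4Cl
Reagents that add atoms: N,N-dimethylformamide CN(C)C=O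
Why: formylation of a lithium acetylide with DMF adds C1; the lithium alkoxide is inert in the cold aprotic medium (no epoxide migration), and the inverse quench keeps the liberated amine from adding to the ynal.

Step 6
Reactants: 7 3-[(2R,3R)-3-(hydroxymethyl)-2-methyloxiran-2-yl]prop-2-ynal
Product: 8 methyl (Z)-5-[(2R,3R)-3-(hydroxymethyl)-2-methyloxiran-2-yl]-2-iodopent-2-en-4-ynoate
Conditions: Ph3P=CHCO2Me, NIS, CH2Cl2, −20 °C; then 7, −20 °C to rt
Reagents that add atoms: methyl (triphenylphosphoranylidene)acetate COC(=O)C=P(c1ccccc1)(c1ccccc1)c1ccccc1; N-iodosuccinimide O=C1CCC(=O)N1I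
Why: Wittig olefination with the α-iodo ylide made in situ should give mainly the (Z)-α-iodoenoate (ester trans to the alkynyl group), which places iodine where C9 must later stand; it adds C10 and C14.

Step 7
Reactants: 8 methyl (Z)-5-[(2R,3R)-3-(hydroxymethyl)-2-methyloxiran-2-yl]-2-iodopent-2-en-4-ynoate
Product: 9 methyl (Z)-5-[(2R,3S)-3-formyl-2-methyloxiran-2-yl]-2-iodopent-2-en-4-ynoate
Conditions: TEMPO (cat.), PhI(OAc)2 (1.1 equiv), CH2Cl2, rt
Reagents that add atoms: none
Why: TEMPO/PhI(OAc)2 oxidation of a primary alcohol stops at the aldehyde in anhydrous medium and is mild enough not to epimerise C5 or open the oxirane.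

Step 8
Reactants: 10 (R)-2,3-O-isopropylideneglyceraldehyde
Product: 11 (S)-4-ethynyl-2,2-dimethyl-1,3-dioxolane
Conditions: dimethyl (1-diazo-2-oxopropyl)phosphonate, K2CO3, MeOH, 0 °C to rt
Reagents that add atoms: dimethyl (1-diazo-2-oxopropyl)phosphonate COP(=O)(OC)C(=[N+]=[N-])C(C)=O
Why: Ohira–Bestmann homologation turns the aldehyde carbon into C7 and adds C11; the mild carbonate base should leave the purchased α-alkoxy centre C8 intact.

Step 9
Reactants: 11 (S)-4-ethynyl-2,2-dimethyl-1,3-dioxolane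
Product: 13 (S)-2,2-dimethyl-4-(propa-1,2-dien-1-yl)-1,3-dioxolane, via propargylamine 12 (not isolated)
Conditions: (CH2O)n, Cy2NH, CuI (0.5 equiv), dioxane, reflux
Reagents that add atoms: formaldehyde C=O
Why: Crabbé homologation (Cu-mediated Mannich reaction to 12, then hydride transfer from N–CH and loss of the imine) adds C13 as the allene terminus; C8 still carries only a poor leaving group, so propargylic substitution cannot compete.

Step 10
Reactants: 13 (S)-2,2-dimethyl-4-(propa-1,2-dien-1-yl)-1,3-dioxolane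
Product: 14 (S)-penta-3,4-diene-1,2-diol
Conditions: AcOH–H2O 4:1, 40 °C
Reagents that add atoms: none
Why: acid hydrolysis of a terminal isopropylidene acetal, under which an unactivated allene and the allenylic C–O bond should survive.

Step 11
Reactants: 14 (S)-penta-3,4-diene-1,2-diol
Product: 15 (S)-1-(triethylsilyloxy)penta-3,4-dien-2-ol
Conditions: TESCl (1.05 equiv), imidazole, CH2Cl2, −78 to −40 °C
Reagents that add atoms: chlorotriethylsilane CC[Si](Cl)(CC)CC
Why: kinetic silylation distinguishes the primary hydroxyl (O9) from the secondary allenylic one (O8) on steric grounds.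

Step 12
Reactants: 15 (S)-1-(triethylsilyloxy)penta-3,4-dien-2-ol; 4 (2S,3S)-2,3-dimethyloxirane-2-carboxylic acid
Product: 17 (S)-1-(triethylsilyloxy)penta-3,4-dien-2-yl (2S,3S)-2,3-dimethyloxirane-2-carboxylate, via mixed anhydride 16 (not isolated)
Conditions: 4, 2,4,6-Cl3C6H2COCl, Et3N, toluene, rt; then 15, DMAP, rt
Reagents that add atoms: none
Why: Yamaguchi esterification joins the hindered α-quaternary acid to the secondary alcohol without breaking a bond at C8, C2' or C3'; acylating O8 here, far from any C14 ester, avoids later 8,14-lactonisation and any O8/O9 differentiation.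

Step 13
Reactants: 17 (S)-1-(triethylsilyloxy)penta-3,4-dien-2-yl (2S,3S)-2,3-dimethyloxirane-2-carboxylate
Product: 18 (S,Z)-4,5-bis(pinacolatoboryl)-1-(triethylsilyloxy)pent-3-en-2-yl (2S,3S)-2,3-dimethyloxirane-2-carboxylate
Conditions: B2pin2, Pt(dba)2 (3 mol %), PCy3 (4 mol %), toluene, 50 °C
Reagents that add atoms: bis(pinacolato)diboron CC1(C)OB(OC1(C)C)B1OC(C)(C)C(C)(C)O1
Why: Pt(0)-catalysed syn-diboration of an allene, in which the bulky phosphine should steer addition to the unsubstituted C11=C13 bond from the side of H7, putting boron on C11 and C13 with C8 cis to CH2B (Z).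

Step 14
Reactants: 18 (S,Z)-4,5-bis(pinacolatoboryl)-1-(triethylsilyloxy)pent-3-en-2-yl (2S,3S)-2,3-dimethyloxirane-2-carboxylate; 9 methyl (Z)-5-[(2R,3S)-3-formyl-2-methyloxiran-2-yl]-2-iodopent-2-en-4-ynoate
Product: 20 9,10-seco alcohol (6R-OH; C11–Bpin; 9-OTES; C10–I), via O-boryl adduct 19 (not isolated)
Conditions: toluene, 4 Å MS, rt to 40 °C; then aq NaHCO3
Reagents that add atoms: none
Why: type I allylboration through a closed chair. The Z-allylboronate fixes the C6/C7 relation (O6 and C8 syn, so O6 anti to C11 along the backbone); the aldehyde reacts in its dipole-opposed conformer (C5–O anti to C=O, attack past H5) to give 6R; the allyl unit reacts with H8 inside and C9 anti; all three elements should point to the same isomer, and the vinylic boron stays on C11.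

Step 15
Reactants: 20 9,10-seco alcohol (6R-OH; C11–Bpin; 9-OTES; C10–I)
Product: 21 9,10-seco 6R-mesylate
Conditions: MsCl, Et3N, CH2Cl2, −20 °C
Reagents that add atoms: methanesulfonyl chloride CS(=O)(=O)Cl
Why: sulfonylation makes O6 a leaving group with retention at C6, and an epoxy-carbinyl mesylate resists ionisation well enough to be carried through the next steps.

Step 16
Reactants: 21 9,10-seco 6R-mesylate
Product: 22 9,10-seco C9 aldehyde
Conditions: (COCl)2, DMSO, CH2Cl2, −78 to −40 °C; Et3N, −78 to 0 °C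
Reagents that add atoms: none
Why: Swern conditions oxidise a primary triethylsilyl ether directly to the aldehyde (silyl transfer to chloride, then alkoxysulfonium elimination), which saves a deprotection, and the low temperature guards C8 against epimerisation.

Step 17
Reactants: 22 9,10-seco C9 aldehyde
Product: 23 ten-membered 2-yne 9S-alcohol (6R-OMs; C11–Bpin)
Conditions: CrCl2 (10 equiv), NiCl2 (cat.), DMSO–THF, 2 mM, rt
Reagents that add atoms: none
Why: Nozaki–Hiyama–Kishi macrocyclisation (Ni inserts into C10–I, Cr adds to the aldehyde) tolerates boronate, mesylate, esters and oxiranes. Only the alkenyl geometry with C9 cis to C2 can close the ring. With C8–O antiperiplanar to the forming bond, the Cr-bound oxygen should take the peripheral site and H9 the inner one, which is 9S (8,9-threo).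

Step 18
Reactants: 23 ten-membered 2-yne 9S-alcohol (6R-OMs; C11–Bpin)
Product: 24 9-O-TBS ether of 23
Conditions: TBSOTf, 2,6-lutidine, CH2Cl2, −78 to 0 °C
Reagents that add atoms: tert-butyldimethylsilyl triflate CC(C)(C)[Si](C)(C)OS(=O)(=O)C(F)(F)F
Why: silylation with the triflate and a hindered base masks the only O–H, which would otherwise protonate the alkenylcopper of step 20; a hindered secondary TBS ether should outlast CsF in DMF.

Step 19
Reactants: 24 9-O-TBS ether of 23
Product: 25 ten-membered (1(10)-cis,2Z)-dienoate 6R-mesylate C11-boronate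
Conditions: H2 (1 atm, 1 equiv uptake), Lindlar catalyst, quinoline, EtOAc, rt
Reagents that add atoms: none
Why: Lindlar semihydrogenation delivers H2 syn to the strained, most strongly adsorbed alkyne to give the 2Z-alkene, while the trisubstituted enoate and the 1,1-disubstituted alkenylboronate should be left alone.

Step 20
Reactants: 25 ten-membered (1(10)-cis,2Z)-dienoate 6R-mesylate C11-boronate
Product: 27 9-O-TBS ether of the target, via caesium acrylate 26 (not isolated)
Conditions: CO2 (1 atm), (IPr)CuCl (10 mol %; IPr = 1,3-bis(2,6-diisopropylphenyl)imidazol-2-ylidene), CsF (3 equiv), DMF, 50 °C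
Reagents that add atoms: carbon dioxide O=C=O
Why: Proposed new method: fluoride converts the C11 boronate into a borate that passes its alkenyl group with retention to (IPr)Cu–F, CO2 inserts into the Cu–C(sp2) bond (C11–C12), and salt exchange with CsF releases the caesium acrylate 26 and regenerates Cu–F. The carboxylate oxygen then displaces the C6 mesylate from the rear in a 5-exo-tet closure (O–C6), so one molecule of CO2 becomes the O–C(=O) edge of the lactone. The closest known reaction types are the Cu(I)-catalysed carboxylation of alkenylboronic esters with CO2, the Cu–NHC three-component coupling of an organocopper, CO2 and an alkyl halide to an ester, and lactone closure of γ-sulfonyloxy carboxylates with inversion; what is new is merging them on a γ-mesyloxy alkenylboronate. C6 is the only centre touched: stereospecific inversion of 6R gives 6S and hence the trans fusion with the untouched C7, and it is geometrically easy because in the extended C5–C8 backbone the C6–OMs bond lies antiperiplanar to C7–C11. The step needs O-alkylation at C6 in preference to E2 loss of MsOH, 6-exo attack on the oxirane at C5, and protodeboronation; the C4–C5 oxirane blocks ionisation at C6 and accelerates SN2 as in glycidyl sulfonates, the five-membered mode outruns the six-membered one, and after step 18 the substrate has no O–H. The esters, the twisted dienoate and both trisubstituted oxiranes should be inert to the soft (NHC)Cu-alkenyl, to CsF and to CO2 at this temperature, so the Michael-sensitive α-methylene lactone appears only after all other C–C bonds are in place.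

Step 21
Reactants: 27 9-O-TBS ether of the target
Product: 28 target CNP0131597.1
Conditions: HF·pyridine, excess pyridine, THF, 0 °C
Reagents that add atoms: none
Why: fluoride-mediated Si–O cleavage under buffered, non-basic conditions should avoid 8→9 acyl migration, conjugate addition to the α-methylene lactone and oxirane opening.

Compound list
1 | methyl angelate | C/C=C(/C)C(=O)OC | starting material
2 | (Z)-2-methylbut-2-en-1-ol | C/C=C(/C)CO | intermediate
3 | [(2R,3S)-2,3-dimethyloxiran-2-yl]methanol | OC[C@@]1(C)O[C@H]1C | intermediate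
4 | (2S,3S)-2,3-dimethyloxirane-2-carboxylic acid | OC(=O)[C@@]1(C)O[C@H]1C | intermediate
5 | (E)-3-methylpent-2-en-4-yn-1-ol | C#C/C(C)=C/CO | starting material
6 | [(2R,3R)-3-ethynyl-3-methyloxiran-2-yl]methanol | OC[C@H]1O[C@]1(C)C#C | intermediate
7 | 3-[(2R,3R)-3-(hydroxymethyl)-2-methyloxiran-2-yl]prop-2-ynal | OC[C@H]1O[C@]1(C)C#CC=O | intermediate
8 | methyl (Z)-5-[(2R,3R)-3-(hydroxymethyl)-2-methyloxiran-2-yl]-2-iodopent-2-en-4-ynoate | OC[C@H]1O[C@]1(C)C#C/C=C(\I)C(=O)OC | intermediate
9 | methyl (Z)-5-[(2R,3S)-3-formyl-2-methyloxiran-2-yl]-2-iodopent-2-en-4-ynoate | O=C[C@H]1O[C@]1(C)C#C/C=C(\I)C(=O)OC | intermediate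
10 | (R)-2,3-O-isopropylideneglyceraldehyde | O=C[C@H]1COC(C)(C)O1 | starting material
11 | (S)-4-ethynyl-2,2-dimethyl-1,3-dioxolane | C#C[C@H]1COC(C)(C)O1 | intermediate
12 | N,N-dicyclohexyl-3-[(S)-2,2-dimethyl-1,3-dioxolan-4-yl]prop-2-yn-1-amine (not isolated) | C1CCCCC1N(CC#C[C@H]1COC(C)(C)O1)C1CCCCC1 | intermediate
13 | (S)-2,2-dimethyl-4-(propa-1,2-dien-1-yl)-1,3-dioxolane | C=C=C[C@H]1COC(C)(C)O1 | intermediate
14 | (S)-penta-3,4-diene-1,2-diol | C=C=C[C@H](O)CO | intermediate
15 | (S)-1-(triethylsilyloxy)penta-3,4-dien-2-ol | C=C=C[C@H](O)CO[Si](CC)(CC)CC | intermediate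
16 | (2S,3S)-2,3-dimethyloxirane-2-carboxylic 2,4,6-trichlorobenzoic anhydride (not isolated) | O=C(OC(=O)[C@@]1(C)O[C@H]1C)c1c(Cl)cc(Cl)cc1Cl | intermediate
17 | (S)-1-(triethylsilyloxy)penta-3,4-dien-2-yl (2S,3S)-2,3-dimethyloxirane-2-carboxylate | C=C=C[C@H](OC(=O)[C@@]1(C)O[C@H]1C)CO[Si](CC)(CC)CC | intermediate
18 | (S,Z)-4,5-bis(pinacolatoboryl)-1-(triethylsilyloxy)pent-3-en-2-yl (2S,3S)-2,3-dimethyloxirane-2-carboxylate (C8 cis to CH2B) | CC1(C)OB(C/C(B2OC(C)(C)C(C)(C)O2)=C\[C@H](OC(=O)[C@@]2(C)O[C@H]2C)CO[Si](CC)(CC)CC)OC1(C)C | intermediate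
19 | O6-pinacolboryl derivative of 20 (not isolated) | CC[Si](CC)(CC)OC[C@@H](OC(=O)[C@@]2(C)O[C@H]2C)[C@@H](C(=C)B2OC(C)(C)C(C)(C)O2)[C@@H](OB2OC(C)(C)C(C)(C)O2)[C@H]1O[C@]1(C)C#C/C=C(\I)C(=O)OC | intermediate
20 | 9,10-seco alcohol: C4, C5, C7, C8 as in 28, 6R-OH (epimeric to 28), 7-[1-(pinacolboryl)vinyl], 8-O-(2S,3S)-epoxyangelate, 9-OTES, 2-yne, (Z)-10-iodo-1(10)-ene methyl ester | CC[Si](CC)(CC)OC[C@@H](OC(=O)[C@@]2(C)O[C@H]2C)[C@@H](C(=C)B2OC(C)(C)C(C)(C)O2)[C@@H](O)[C@H]1O[C@]1(C)C#C/C=C(\I)C(=O)OC | intermediate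
21 | 6R-mesylate of 20 | CC[Si](CC)(CC)OC[C@@H](OC(=O)[C@@]1(C)O[C@H]1C)[C@@H](C(=C)B1OC(C)(C)C(C)(C)O1)[C@@H](OS(C)(=O)=O)[C@H]1O[C@]1(C)C#C/C=C(\I)C(=O)OC | intermediate
22 | C9 aldehyde from 21 | O=C[C@@H](OC(=O)[C@@]2(C)O[C@H]2C)[C@@H](C(=C)B2OC(C)(C)C(C)(C)O2)[C@@H](OS(C)(=O)=O)[C@H]1O[C@]1(C)C#C/C=C(\I)C(=O)OC | intermediate
23 | ten-membered ring: 9S-OH, 1(10)-cis-enoate, 2-yne, 4R,5R-oxirane, 6R-OMs, C11–Bpin, 8S-epoxyangelate | CS(=O)(=O)O[C@@H]2[C@H](C(=C)B3OC(C)(C)C(C)(C)O3)[C@H](OC(=O)[C@@]3(C)O[C@H]3C)[C@@H](O)/C(C(=O)OC)=C\C#C[C@@]1(C)O[C@H]21 | intermediate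
24 | 9-O-TBS ether of 23 | CS(=O)(=O)O[C@@H]2[C@H](C(=C)B3OC(C)(C)C(C)(C)O3)[C@H](OC(=O)[C@@]3(C)O[C@H]3C)[C@@H](O[Si](C)(C)C(C)(C)C)/C(C(=O)OC)=C\C#C[C@@]1(C)O[C@H]21 | intermediate
25 | 2Z-alkene from 24 (6R-OMs, C11–Bpin, 9-OTBS) | CS(=O)(=O)O[C@@H]2[C@H](C(=C)B3OC(C)(C)C(C)(C)O3)[C@H](OC(=O)[C@@]3(C)O[C@H]3C)[C@@H](O[Si](C)(C)C(C)(C)C)/C(C(=O)OC)=C\C=C/[C@@]1(C)O[C@H]21 | intermediate
26 | caesium 2-substituted acrylate (C11–CO2Cs, 6R-OMs; not isolated) | [Cs+].CS(=O)(=O)O[C@@H]2[C@H](C(=C)C(=O)[O-])[C@H](OC(=O)[C@@]3(C)O[C@H]3C)[C@@H](O[Si](C)(C)C(C)(C)C)/C(C(=O)OC)=C\C=C/[C@@]1(C)O[C@H]21 | intermediate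
27 | 9-O-TBS ether of the target (6S, trans-fused α-methylene-γ-lactone) | C=C1C(=O)O[C@H]2[C@H]1[C@H](OC(=O)[C@@]1(C)O[C@H]1C)[C@@H](O[Si](C)(C)C(C)(C)C)/C(C(=O)OC)=C\C=C/[C@@]1(C)O[C@H]21 | intermediate
28 | CNP0131597.1 | C=C1C(=O)O[C@H]2[C@H]1[C@H](OC(=O)[C@@]1(C)O[C@H]1C)[C@@H](O)/C(C(=O)OC)=C\C=C/[C@@]1(C)O[C@H]21 | target

Total step count: 21.
Longest linear sequence: 14 steps (steps 8–21, from 10).

Steps most likely to fail

Step 20. The alkenylcopper may be protonated instead of carboxylated. Boron-to-copper transfer from the hindered pinacol ester may be so slow that base-induced E2 loss of methanesulfonic acid toward C7 takes over. The silyl ether may also be lost early.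
The fallback separates the two events and uses known chemistry only. It starts from 25. CsOAc with 18-crown-6 in warm toluene–DMF displaces the mesylate intermolecularly with inversion to give the 6S acetate F1. The established Cu-catalysed carboxylation of the alkenylboronate (CO2, CsF, acidic work-up), now with no leaving group in the molecule, gives the acrylic acid F2. K2CO3 in MeOH removes the secondary acetate in preference to the α-quaternary epoxyangelate to give the hydroxy acid F3. On mild acidification this closes by ordinary acyl substitution, with retention at C6, and rejoins the route at 27.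

Step 17. Facial selectivity at C9 may be poor, iodine may be lost reductively, or intermolecular coupling may compete with ring closure.
The fallback makes C9 stereoconvergent. It starts from 22 and accepts the ring closure as a mixture of 23 and its 9-epimer F4. Dess–Martin oxidation takes both to the alkylidene β-keto ester F5. Luche 1,2-reduction at −78 °C, with hydride arriving antiperiplanar to the C8–O bond (the polar model gives the 8,9-syn product for a ketone), returns to 23.

Step 13. Pt(0) may ionise the allenylic ester, the product may suffer vinylogous boron–oxygen elimination, or addition may occur at the internal C=C.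
The fallback postpones the acylation so that C8 carries a poor leaving group during all the boron chemistry. It starts from 13. Diboration gives the acetonide bis-boronate F6, and allylboration of 9 gives the acetonide alcohol F7. Mesylation gives the acetonide mesylate F8, and mild aqueous acid gives the 8,9-diol F9. Primary-selective silylation gives the 9-O-TES 8-alcohol F10, and Yamaguchi esterification with 4 rejoins the route at 21.

Further compounds
F1 | step 20 | 6S acetate (C11–Bpin, 9-OTBS) | CC(=O)O[C@H]2[C@H](C(=C)B3OC(C)(C)C(C)(C)O3)[C@H](OC(=O)[C@@]3(C)O[C@H]3C)[C@@H](O[Si](C)(C)C(C)(C)C)/C(C(=O)OC)=C\C=C/[C@@]1(C)O[C@H]21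
F2 | step 20 | acrylic acid (C11–CO2H, 6S-OAc) | CC(=O)O[C@H]2[C@H](C(=C)C(=O)O)[C@H](OC(=O)[C@@]3(C)O[C@H]3C)[C@@H](O[Si](C)(C)C(C)(C)C)/C(C(=O)OC)=C\C=C/[C@@]1(C)O[C@H]21
F3 | step 20 | hydroxy acid (C11–CO2H, 6S-OH) | O[C@H]2[C@H](C(=C)C(=O)O)[C@H](OC(=O)[C@@]3(C)O[C@H]3C)[C@@H](O[Si](C)(C)C(C)(C)C)/C(C(=O)OC)=C\C=C/[C@@]1(C)O[C@H]21
F4 | step 17 | 9-epimer of 23 | CS(=O)(=O)O[C@@H]2[C@H](C(=C)B3OC(C)(C)C(C)(C)O3)[C@H](OC(=O)[C@@]3(C)O[C@H]3C)[C@H](O)/C(C(=O)OC)=C\C#C[C@@]1(C)O[C@H]21
F5 | step 17 | alkylidene β-keto ester (C9 ketone) | CS(=O)(=O)O[C@@H]2[C@H](C(=C)B3OC(C)(C)C(C)(C)O3)[C@H](OC(=O)[C@@]3(C)O[C@H]3C)C(=O)/C(C(=O)OC)=C\C#C[C@@]1(C)O[C@H]21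
F6 | step 13 | acetonide bis-boronate | CC1(C)OB(C/C(B2OC(C)(C)C(C)(C)O2)=C\[C@H]2COC(C)(C)O2)OC1(C)C
F7 | step 13 | acetonide alcohol (6R-OH) | CC1(C)OC[C@@H](O1)[C@@H](C(=C)B2OC(C)(C)C(C)(C)O2)[C@@H](O)[C@H]2O[C@]2(C)C#C/C=C(\I)C(=O)OC
F8 | step 13 | acetonide mesylate | CC1(C)OC[C@@H](O1)[C@@H](C(=C)B2OC(C)(C)C(C)(C)O2)[C@@H](OS(C)(=O)=O)[C@H]2O[C@]2(C)C#C/C=C(\I)C(=O)OC
F9 | step 13 | 8,9-diol | OC[C@@H](O)[C@@H](C(=C)B1OC(C)(C)C(C)(C)O1)[C@@H](OS(C)(=O)=O)[C@H]1O[C@]1(C)C#C/C=C(\I)C(=O)OC
F10 | step 13 | 9-O-TES 8-alcohol | CC[Si](CC)(CC)OC[C@@H](O)[C@@H](C(=C)B1OC(C)(C)C(C)(C)O1)[C@@H](OS(C)(=O)=O)[C@H]1O[C@]1(C)C#C/C=C(\I)C(=O)OC
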